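## Retrosynthetic overview

1. Target 22 ⇐ mono-O-sulfation at the unhindered C3–OH of the C2-symmetric tetrol nostoxanthin 20.
2. 20 ⇐ double Wittig of two C15 phosphonium salts 16 with C10 dialdehyde 17; 16 ⇐ (2R,3R)-2,3-dihydroxy-β-ionone 13 (vinyl Grignard, then PPh3·HBr).
3. 13 ⇐ epoxide-initiated cation–olefin cyclisation of the unprotected acyclic epoxy-hydroxy-pseudoionone 11 (ψ-end → β-ring, as in 2-hydroxy-carotenoid biogenesis from a 1,2-epoxide); C2 and C3 are carried in from the open chain.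
4. 11 ⇐ two C5 units, prenal 4 and methyl 3-methylbut-2-enoate 1: asymmetric vinylogous aldol sets C3, hydroxyl-directed threo epoxidation sets C2, then a three-carbon extension.
5. Ring order: a single six-membered ring closure (step 6, C13 stage) supplies both end rings; they are joined afterwards and no other ring is formed.

Assumptions: the (R,R)-catalyst in step 2 is taken to deliver the nucleophile to the Re face of prenal (5R); this is checked on 6 by Mosher analysis and the antipodal catalyst is used if the sense is opposite. The hydrogen sulfate 22 is handled as its sodium or pyridinium salt; the SMILES shows the neutral acid. Dialdehyde 17 is bought as the industrial C10 building block.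

## Route

Step 1
Reactants: 1 methyl 3-methylbut-2-enoate
Product: 3 (1Z)-tert-butyl[(1-methoxy-3-methylbuta-1,3-dien-1-yl)oxy]dimethylsilane, via lithium dienolate 2 (not isolated)
Conditions: LiN(iPr)2 (1.1 equiv), THF, −78 °C; TBSCl, DMPU, −78 °C → rt; distil
Reagents that add atoms: tert-butyldimethylsilyl chloride, CC(C)(C)[Si](C)(C)Cl
Why: γ-deprotonation of the enoate gives the extended dienolate, which is O-silylated (silyl ketene acetal formation); no stereocentre is made and the acetal geometry is inconsequential.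

Step 2
Reactants: 3 (1Z)-tert-butyl[(1-methoxy-3-methylbuta-1,3-dien-1-yl)oxy]dimethylsilane; 4 3-methylbut-2-enal (prenal)
Product: 6 methyl (2E,5R)-5-hydroxy-3,7-dimethylocta-2,6-dienoate, via trichlorosilyl ether 5 (not isolated)
Conditions: SiCl4 (1.1 equiv), (R,R)-N,N'-bis(3,5-dimethyl-4-oxido-3,5-dihydro-4H-dinaphtho[2,1-d:1',2'-f][1,3,2]diazaphosphepin-4-yl)-N,N'-dimethylpentane-1,5-diamine (2 mol %), iPr2NEt (10 mol %), CH2Cl2, −78 °C; sat. aq. NaHCO3
Reagents that add atoms: none
Why: catalytic enantioselective vinylogous Mukaiyama aldol in which the phosphoramide-bound trichlorosilyl cation activates the enal and the dienolate attacks through its γ-carbon (s-trans, hence 2E) on the Re face, setting the carbinol carbon (later ring C3) as R.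

Step 3
Reactants: 6 methyl (2E,5R)-5-hydroxy-3,7-dimethylocta-2,6-dienoate
Product: 7 methyl (2E,5R)-5-[(2S)-3,3-dimethyloxiran-2-yl]-5-hydroxy-3-methylpent-2-enoate
Conditions: mCPBA (1.05 equiv), NaHCO3, CH2Cl2, 0 °C; chromatography (removes minor erythro isomer)
Reagents that add atoms: meta-chloroperoxybenzoic acid, OOC(=O)c1cccc(Cl)c1
Why: hydroxyl-directed (Henbest) peracid epoxidation of the electron-rich trisubstituted alkene only (the enoate is inert); A(1,3) strain from the cis methyl holds the carbinol H in the alkene plane, so oxygen is delivered syn to OH and gives the threo (5R,2'S) epoxy alcohol (about 95:5 expected for this substitution pattern), which sets ring C2.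

Step 4
Reactants: 7 methyl (2E,5R)-5-[(2S)-3,3-dimethyloxiran-2-yl]-5-hydroxy-3-methylpent-2-enoate
Product: 8 (2E,5R)-5-[(2S)-3,3-dimethyloxiran-2-yl]-3-methylpent-2-ene-1,5-diol
Conditions: iBu2AlH (3.3 equiv), CH2Cl2, −78 °C; aq. KNaC4H4O6
Reagents that add atoms: none
Why: 1,2-reduction of the enoate to the allylic alcohol by the aluminium hydride at low temperature, where the trisubstituted oxirane is not opened; no stereocentre is touched.

Step 5
Reactants: 8 (2E,5R)-5-[(2S)-3,3-dimethyloxiran-2-yl]-3-methylpent-2-ene-1,5-diol; 9 1-(triphenylphosphoranylidene)propan-2-one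
Product: 11 (3E,5E,8R)-8-[(2S)-3,3-dimethyloxiran-2-yl]-8-hydroxy-6-methylocta-3,5-dien-2-one, via epoxy enal 10 (not isolated)
Conditions: MnO2 (15 equiv), 9 (1.3 equiv), CH2Cl2, reflux
Reagents that add atoms: none
Why: tandem allylic oxidation–Wittig olefination; MnO2 oxidises only the primary allylic alcohol (the secondary carbinol is no longer allylic) and the stabilised ylide traps the enal E-selectively to give the dienone.

Step 6
Reactants: 11 (3E,5E,8R)-8-[(2S)-3,3-dimethyloxiran-2-yl]-8-hydroxy-6-methylocta-3,5-dien-2-one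
Product: 13 (3E)-4-[(4R,5R)-4,5-dihydroxy-2,6,6-trimethylcyclohex-1-en-1-yl]but-3-en-2-one, via 4,5-ene isomer 12 (not isolated)
Conditions: Ph4PBF4 (10 mol %), (CF3)2CHOH, 0 °C → rt; evaporate; then NaOMe (0.3 equiv), MeOH, 25–40 °C
Reagents that add atoms: none
Why: Proposed new method: the fluoroalcohol (helped by the vicinal OH hydrogen bond) ionises the oxirane at its tertiary carbon, and C6 of the γ,δ-olefin of the dienone attacks anti through a chair transition state with C2–O and C3–OH equatorial, closing the six-membered ring; the carbonyl disfavours five-ring closure through C5 exactly as in the acid cyclisation of pseudoionone to ionones, proton loss gives mainly the 4,5-ene 12, and methoxide moves the double bond into conjugation (α-ionone → β-ionone type isomerisation) to give 13; closest known reactions are the pseudoionone → ionone cyclisation and the fluoroalcohol- or Lewis-acid-promoted cyclisation of 6,7-epoxygeranyl esters; both stereocentres come unchanged from 11 because the C2–O and C3–O bonds are never broken.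

Step 7
Reactants: 13 (3E)-4-[(4R,5R)-4,5-dihydroxy-2,6,6-trimethylcyclohex-1-en-1-yl]but-3-en-2-one; 14 vinylmagnesium bromide
Product: 15 (1E)-1-[(4R,5R)-4,5-dihydroxy-2,6,6-trimethylcyclohex-1-en-1-yl]-3-methylpenta-1,4-dien-3-ol (both C3 epimers)
Conditions: CH2=CHMgBr (4 equiv), THF, −20 → 0 °C; H2O
Reagents that add atoms: none
Why: Grignard 1,2-addition to the dienone carbonyl after deprotonation of the two hydroxyls; the new tertiary carbinol centre forms as both epimers and is erased in step 8.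

Step 8
Reactants: 15 (1E)-1-[(4R,5R)-4,5-dihydroxy-2,6,6-trimethylcyclohex-1-en-1-yl]-3-methylpenta-1,4-dien-3-ol
Product: 16 {(2E,4E)-5-[(4R,5R)-4,5-dihydroxy-2,6,6-trimethylcyclohex-1-en-1-yl]-3-methylpenta-2,4-dien-1-yl}triphenylphosphonium bromide
Conditions: PPh3·HBr (1.05 equiv), MeOH, 0 °C → rt; crystallise
Reagents that add atoms: triphenylphosphine hydrobromide, [Br-].c1ccc(cc1)[PH+](c1ccccc1)c1ccccc1
Why: ionisation of the tertiary bis-allylic alcohol to a pentadienyl cation and SN1' capture by PPh3 at the primary terminus (allylic transposition) gives the C15 Wittig salt, mainly 2E; the secondary ring diol does not ionise.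

Step 9
Reactants: 16 {(2E,4E)-5-[(4R,5R)-4,5-dihydroxy-2,6,6-trimethylcyclohex-1-en-1-yl]-3-methylpenta-2,4-dien-1-yl}triphenylphosphonium bromide (2.2 equiv); 17 (2E,4E,6E)-2,7-dimethylocta-2,4,6-trienedial
Product: 20 (all-E,2R,3R,2'R,3'R)-β,β-carotene-2,3,2',3'-tetrol (nostoxanthin), via ylide 18 (not isolated), via C25 aldehyde 19 (not isolated)
Conditions: NaOMe (2.4 equiv), MeOH/CH2Cl2, 0 °C → rt; then EtOH, reflux (Z → E); crystallise
Reagents that add atoms: none
Why: double Wittig olefination (C15 + C10 + C15), which tolerates free hydroxyls, followed by thermal isomerisation of the 11Z isomers to the all-E polyene; the four stereocentres are untouched.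

Step 10
Reactants: 20 (all-E,2R,3R,2'R,3'R)-β,β-carotene-2,3,2',3'-tetrol
Product: 22 (all-E,2R,3R,2'R,3'R)-2,2',3'-trihydroxy-β,β-caroten-3-yl hydrogen sulfate (CNP0229621.3), via pyridinium sulfate 21 (not isolated)
Conditions: SO3·pyridine (1.0 equiv), pyridine/DMF, 0 °C, stop near 50 % conversion; reversed-phase separation (20 recycled); H+-form sulfonic acid resin, MeOH, 0 °C
Reagents that add atoms: sulfur trioxide–pyridine complex, [O-]S(=O)(=O)[n+]1ccccc1
Why: O-sulfation with a sulfur trioxide–amine complex goes to the unhindered C3 hydroxyl in preference to the neopentyl C2 hydroxyl beside the gem-dimethyl carbon, and limiting reagent on the C2-symmetric tetrol gives the mono-sulfate (either end is the same compound) with retention at C3.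

## Compound list

1 | methyl 3-methylbut-2-enoate | COC(=O)C=C(C)C | starting material
2 | lithium 1-methoxy-3-methylbuta-1,3-dien-1-olate | [Li+].C=C(C)/C=C(/OC)[O-] | intermediate
3 | (1Z)-tert-butyl[(1-methoxy-3-methylbuta-1,3-dien-1-yl)oxy]dimethylsilane | C=C(C)/C=C(/OC)O[Si](C)(C)C(C)(C)C | intermediate
4 | 3-methylbut-2-enal | CC(C)=CC=O | starting material
5 | methyl (2E,5R)-3,7-dimethyl-5-[(trichlorosilyl)oxy]octa-2,6-dienoate | COC(=O)/C=C(\C)C[C@@H](O[Si](Cl)(Cl)Cl)C=C(C)C | intermediate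
6 | methyl (2E,5R)-5-hydroxy-3,7-dimethylocta-2,6-dienoate | COC(=O)/C=C(\C)C[C@@H](O)C=C(C)C | intermediate
7 | methyl (2E,5R)-5-[(2S)-3,3-dimethyloxiran-2-yl]-5-hydroxy-3-methylpent-2-enoate | COC(=O)/C=C(\C)C[C@@H](O)[C@@H]1OC1(C)C | intermediate
8 | (2E,5R)-5-[(2S)-3,3-dimethyloxiran-2-yl]-3-methylpent-2-ene-1,5-diol | OC/C=C(\C)C[C@@H](O)[C@@H]1OC1(C)C | intermediate
9 | 1-(triphenylphosphoranylidene)propan-2-one | CC(=O)C=P(c1ccccc1)(c1ccccc1)c1ccccc1 | starting material
10 | (2E,5R)-5-[(2S)-3,3-dimethyloxiran-2-yl]-5-hydroxy-3-methylpent-2-enal | O=C/C=C(\C)C[C@@H](O)[C@@H]1OC1(C)C | intermediate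
11 | (3E,5E,8R)-8-[(2S)-3,3-dimethyloxiran-2-yl]-8-hydroxy-6-methylocta-3,5-dien-2-one | CC(=O)/C=C/C=C(\C)C[C@@H](O)[C@@H]1OC1(C)C | intermediate
12 | (3E)-4-[(1R,4R,5R)-4,5-dihydroxy-2,6,6-trimethylcyclohex-2-en-1-yl]but-3-en-2-one | CC(=O)/C=C/[C@@H]1C(C)=C[C@@H](O)[C@H](O)C1(C)C | intermediate
13 | (3E)-4-[(4R,5R)-4,5-dihydroxy-2,6,6-trimethylcyclohex-1-en-1-yl]but-3-en-2-one | CC(=O)/C=C/C1=C(C)C[C@@H](O)[C@H](O)C1(C)C | intermediate
14 | vinylmagnesium bromide | C=C[Mg]Br | starting material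
15 | (1E)-1-[(4R,5R)-4,5-dihydroxy-2,6,6-trimethylcyclohex-1-en-1-yl]-3-methylpenta-1,4-dien-3-ol (C3 epimers) | C=CC(C)(O)/C=C/C1=C(C)C[C@@H](O)[C@H](O)C1(C)C | intermediate
16 | {(2E,4E)-5-[(4R,5R)-4,5-dihydroxy-2,6,6-trimethylcyclohex-1-en-1-yl]-3-methylpenta-2,4-dien-1-yl}triphenylphosphonium bromide | CC1=C(/C=C/C(C)=C/C[P+](c2ccccc2)(c2ccccc2)c2ccccc2)C(C)(C)[C@@H](O)[C@H](O)C1.[Br-] | intermediate
17 | (2E,4E,6E)-2,7-dimethylocta-2,4,6-trienedial | O=C/C(C)=C/C=C/C=C(C)/C=O | starting material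
18 | {(2E,4E)-5-[(4R,5R)-4,5-dihydroxy-2,6,6-trimethylcyclohex-1-en-1-yl]-3-methylpenta-2,4-dien-1-ylidene}triphenylphosphorane | CC1=C(/C=C/C(C)=C/C=P(c2ccccc2)(c2ccccc2)c2ccccc2)C(C)(C)[C@@H](O)[C@H](O)C1 | intermediate
19 | (2E,4E,6E,8E,10E,12E)-13-[(4R,5R)-4,5-dihydroxy-2,6,6-trimethylcyclohex-1-en-1-yl]-2,7,11-trimethyltrideca-2,4,6,8,10,12-hexaenal | CC1=C(/C=C/C(C)=C/C=C/C(C)=C/C=C/C=C(C)/C=O)C(C)(C)[C@@H](O)[C@H](O)C1 | intermediate
20 | (all-E,2R,3R,2'R,3'R)-β,β-carotene-2,3,2',3'-tetrol (nostoxanthin) | CC1=C(/C=C/C(C)=C/C=C/C(C)=C/C=C/C=C(C)/C=C/C=C(C)/C=C/C2=C(C)C[C@@H](O)[C@H](O)C2(C)C)C(C)(C)[C@@H](O)[C@H](O)C1 | intermediate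
21 | pyridinium (all-E,2R,3R,2'R,3'R)-2,2',3'-trihydroxy-β,β-caroten-3-yl sulfate | CC1=C(/C=C/C(C)=C/C=C/C(C)=C/C=C/C=C(C)/C=C/C=C(C)/C=C/C2=C(C)C[C@@H](OS(=O)(=O)[O-])[C@H](O)C2(C)C)C(C)(C)[C@@H](O)[C@H](O)C1.c1cc[nH+]cc1 | intermediate
22 | (all-E,2R,3R,2'R,3'R)-2,2',3'-trihydroxy-β,β-caroten-3-yl hydrogen sulfate | CC1=C(/C=C/C(C)=C/C=C/C(C)=C/C=C/C=C(C)/C=C/C=C(C)/C=C/C2=C(C)C[C@@H](OS(=O)(=O)O)[C@H](O)C2(C)C)C(C)(C)[C@@H](O)[C@H](O)C1 | target

## Step count and risks

Total steps: 10. Longest linear sequence: 10 (1 → 22); 4, 9, 14 and 17 enter as purchased materials.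

Most likely to fail, in order: step 6, step 10, step 2.

Step 6 (cyclisation with a deactivated dienone terminator and a free vicinal hydroxyl; hydride shift to the α-hydroxy ketone or ether bridging may win). The fallback sets out from 8 and moves the ring closure to the C10 stage with an electron-rich alkene. Silylation (TBSCl, imidazole, DMF) gives (2E,5R)-1,5-bis[(tert-butyldimethylsilyl)oxy]-5-[(2S)-3,3-dimethyloxiran-2-yl]-3-methylpent-2-ene F1. MeAlCl2 in CH2Cl2 at −78 °C then closes the ring as for epoxygeranyl ethers, giving (1R,2R,5R)-2-[(tert-butyldimethylsilyl)oxy]-5-{[(tert-butyldimethylsilyl)oxy]methyl}-4,6,6-trimethylcyclohex-3-en-1-ol F2 (with some exocyclic alkene isomer, which converges later). Bu4NF gives (1R,2R,5R)-5-(hydroxymethyl)-4,6,6-trimethylcyclohex-3-ene-1,2-diol F3. TEMPO/PhI(OAc)2 oxidises the primary alcohol selectively to (1R,4R,5R)-4,5-dihydroxy-2,6,6-trimethylcyclohex-2-ene-1-carbaldehyde F4. Aldol condensation with acetone (NaOH) followed by base-mediated conjugation passes through 12 and comes back to the route at 13.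

Step 10 (statistical mono-sulfation; 3-OH versus 2-OH selectivity and over-sulfation). The fallback sets out from 16 and 17 and places the sulfate before the second ring is attached. Wittig reaction of 16 with a threefold excess of 17 gives the C25 aldehyde 19, which is isolated. It carries only one 3-OH; sulfation with SO3·pyridine, if needed through the 2,3-O-dibutylstannylene acetal (Bu2SnO, then SO3·NMe3), gives (2E,4E,6E,8E,10E,12E)-13-[(4R,5R)-5-hydroxy-2,6,6-trimethyl-4-(sulfooxy)cyclohex-1-en-1-yl]-2,7,11-trimethyltrideca-2,4,6,8,10,12-hexaenal F5, and any 2-sulfate is removed at this smaller stage. A second Wittig reaction of F5 with 16 (NaOMe, MeOH) comes back directly at 22.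

Step 2 (enantioselectivity, γ-selectivity and catalyst sense with a β,β-disubstituted enal). The fallback sets out from 3 and 4 and replaces catalyst control by resolution. TiCl4 in CH2Cl2 at −78 °C gives racemic methyl (2E)-5-hydroxy-3,7-dimethylocta-2,6-dienoate F6. Sharpless kinetic resolution (Ti(OiPr)4, L-(+)-diisopropyl tartrate, tBuOOH, 4 Å sieves, CH2Cl2, −20 °C, run past 60 % conversion because the cis methyl lowers the rate ratio) consumes the (S)-enantiomer as methyl (2E,5S)-5-[(2S)-3,3-dimethyloxiran-2-yl]-5-hydroxy-3-methylpent-2-enoate F7, which is discarded. The unreacted (R)-alcohol is 6, where the route is rejoined.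

## Further compounds

F1 | step 6 | (2E,5R)-1,5-bis[(tert-butyldimethylsilyl)oxy]-5-[(2S)-3,3-dimethyloxiran-2-yl]-3-methylpent-2-ene | CC(C)(C)[Si](C)(C)OC/C=C(\C)C[C@@H](O[Si](C)(C)C(C)(C)C)[C@@H]1OC1(C)C
F2 | step 6 | (1R,2R,5R)-2-[(tert-butyldimethylsilyl)oxy]-5-{[(tert-butyldimethylsilyl)oxy]methyl}-4,6,6-trimethylcyclohex-3-en-1-ol | CC(C)(C)[Si](C)(C)OC[C@@H]1C(C)=C[C@@H](O[Si](C)(C)C(C)(C)C)[C@H](O)C1(C)C
F3 | step 6 | (1R,2R,5R)-5-(hydroxymethyl)-4,6,6-trimethylcyclohex-3-ene-1,2-diol | OC[C@@H]1C(C)=C[C@@H](O)[C@H](O)C1(C)C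
F4 | step 6 | (1R,4R,5R)-4,5-dihydroxy-2,6,6-trimethylcyclohex-2-ene-1-carbaldehyde | O=C[C@@H]1C(C)=C[C@@H](O)[C@H](O)C1(C)C
F5 | step 10 | (2E,4E,6E,8E,10E,12E)-13-[(4R,5R)-5-hydroxy-2,6,6-trimethyl-4-(sulfooxy)cyclohex-1-en-1-yl]-2,7,11-trimethyltrideca-2,4,6,8,10,12-hexaenal | CC1=C(/C=C/C(C)=C/C=C/C(C)=C/C=C/C=C(C)/C=O)C(C)(C)[C@@H](O)[C@H](OS(=O)(=O)O)C1
F6 | step 2 | racemic methyl (2E)-5-hydroxy-3,7-dimethylocta-2,6-dienoate | COC(=O)/C=C(\C)CC(O)C=C(C)C
F7 | step 2 | methyl (2E,5S)-5-[(2S)-3,3-dimethyloxiran-2-yl]-5-hydroxy-3-methylpent-2-enoate | COC(=O)/C=C(\C)C[C@H](O)[C@@H]1OC1(C)C
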